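**Assumption:** the target has no stereocentre and is achiral, so the structure as drawn is its only stereoisomer and no step needs stereocontrol.

## Retrosynthetic overview

1. Target 7 ⇒ 6: the last bond made is the aryl C–OMe bond at the one open position type of the oxygenated ring (dehydrogenative C–H methoxylation). Compound 6 is mirror-symmetric, so its two free ring positions are equivalent and only one regioisomer can form.
2. 6 ⇒ 3 + 4: the aryl–CH2 bond comes from lithiation between the two OMe groups and opening of 2,2-dimethyloxetane, which brings the tertiary alcohol with it.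
3. 3 ⇒ 1 + 2: the aryl–CH2 bond of the bibenzyl comes from a Kumada coupling.
4. No ring is formed in the route; both benzene rings are bought.

## Route

Step 1
Reactants: 1 1-bromo-3,5-dimethoxybenzene; 2 (2-phenylethyl)magnesium chloride
Product: 3 1,3-dimethoxy-5-(2-phenylethyl)benzene
Conditions: 2 (1.3 equiv), NiCl2(dppp) (2 mol %), THF, 0 °C to 40 °C
Reagents that add atoms: none
Why: Kumada–Corriu coupling, in which zerovalent nickel inserts into the aryl C–Br bond, the primary alkyl Grignard transmetalates and the chelating diphosphine favours reductive elimination over β-hydride loss; the methyl ethers are inert and no stereocentre is formed.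

Step 2
Reactants: 3 1,3-dimethoxy-5-(2-phenylethyl)benzene; 4 2,2-dimethyloxetane
Product: 6 4-[2,6-dimethoxy-4-(2-phenylethyl)phenyl]-2-methylbutan-2-ol, via aryllithium 5 (not isolated)
Conditions: n-BuLi (1.1 equiv), THF, 0 °C to rt, 1.5 h; then −78 °C, 4 (1.3 equiv), BF3·OEt2 (1.2 equiv), −78 °C to −30 °C; H2O
Reagents that add atoms: none
Why: Directed ortho-metalation takes the proton flanked by both OMe groups (the doubly activated site, as for other 5-alkylresorcinol dimethyl ethers), and the aryllithium opens the BF3-activated oxetane by SN2 attack at its unsubstituted O–CH2 carbon, giving the 3-hydroxy-3-methylbutyl chain directly with no stereocentre formed.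

Step 3
Reactants: 6 4-[2,6-dimethoxy-4-(2-phenylethyl)phenyl]-2-methylbutan-2-ol
Product: 7 4-[2,3,6-trimethoxy-4-(2-phenylethyl)phenyl]-2-methylbutan-2-ol
Conditions: 9-mesityl-3,6-di-tert-butyl-10-phenylacridinium tetrafluoroborate (5 mol %), TEMPO (20 mol %), O2 (1 atm), MeOH/1,2-dichloroethane 1:3, 455 nm LEDs, 25 °C; stop at about 70% conversion and recover 6
Reagents that add atoms: methanol, CO
Why: Proposed new method: a dehydrogenative arene C–H/methanol coupling through the arene cation radical, in which the excited acridinium (about +2.1 V vs SCE) oxidises only the dialkyl-dimethoxy ring of 6 (about +1.4 V; the phenyl ring lies above +2.2 V), methanol adds at one of the two equivalent free positions (ortho to one OMe and para to the other, where the positive charge resides), TEMPO removes the hydrogen atom from the cyclohexadienyl radical and O2 returns both the acridine radical and TEMPO-H, while the side-chain OH can reach only OMe-bearing ring carbons in a six-membered closure and such ipso adducts should revert because O2 outcompetes their reduction; the closest known reaction type is the acridinium/TEMPO/O2 C–H amination of arenes with azoles together with the photocatalytic alkoxylation of benzene, and to my knowledge neither has been shown for methanol on a tetrasubstituted dimethoxyarene; no stereocentre is involved.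

## Compound list

1 | 1-bromo-3,5-dimethoxybenzene | COc1cc(Br)cc(OC)c1 | starting material
2 | (2-phenylethyl)magnesium chloride | Cl[Mg]CCc1ccccc1 | starting material
3 | 1,3-dimethoxy-5-(2-phenylethyl)benzene | COc1cc(CCc2ccccc2)cc(OC)c1 | intermediate
4 | 2,2-dimethyloxetane | CC1(C)CCO1 | starting material
5 | [2,6-dimethoxy-4-(2-phenylethyl)phenyl]lithium | [Li]c1c(OC)cc(CCc2ccccc2)cc1OC | intermediate
6 | 4-[2,6-dimethoxy-4-(2-phenylethyl)phenyl]-2-methylbutan-2-ol | COc1cc(CCc2ccccc2)cc(OC)c1CCC(C)(C)O | intermediate
7 | 4-[2,3,6-trimethoxy-4-(2-phenylethyl)phenyl]-2-methylbutan-2-ol | COc1cc(CCc2ccccc2)c(OC)c(OC)c1CCC(C)(C)O | target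

## Step count and risks

Total step count: 3. Longest linear sequence: 3 steps (1 → 3 → 6 → 7).

The three steps most likely to fail, most risky first:

**Step 3 (proposed C–H methoxylation).** The product is about 0.3 V easier to oxidise than 6, so it can quench the catalyst, stall the reaction or be methoxylated again at its last ring position. Oxidation at the benzylic CH2 groups is a second risk. The fallback uses known chemistry and sets out from 6. NBS (1.05 equiv) in MeCN at 0 °C brominates the only activated ring position to give 4-[3-bromo-2,6-dimethoxy-4-(2-phenylethyl)phenyl]-2-methylbutan-2-ol F3. An Ullmann-type methoxylation (NaOMe, CuI 10 mol %, DMF/MeOH, 110 °C) then replaces bromide by methoxide, and the route is rejoined at the target 7. The tertiary alcohol is a spectator in both operations.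

**Step 2 (oxetane opening).** BF3 may ionise the oxetane at its tertiary carbon, or the hindered aryllithium may transfer to boron instead of attacking carbon. The fallback sets out from 3 through the same aryllithium 5. Alkylation with prenyl bromide (CuBr·SMe2 10 mol %, THF, −78 °C to rt) gives 1,3-dimethoxy-2-(3-methylbut-2-en-1-yl)-5-(2-phenylethyl)benzene F2. Mukaiyama hydration (Co(acac)2 20 mol %, PhSiH3, O2, THF, rt) then adds water in the Markovnikov sense to the trisubstituted alkene, and the route is rejoined at 6.

**Step 1 (Kumada coupling).** β-Hydride elimination from the phenethyl–nickel species, or Grignard homocoupling, could lower the yield. The fallback sets out from 1. A Mizoroki–Heck reaction with styrene (Pd(OAc)2 2 mol %, P(o-tol)3, NaOAc, DMF, 120 °C) gives (E)-1,3-dimethoxy-5-(2-phenylethenyl)benzene F1. Hydrogenation (H2 1 atm, Pd/C, EtOAc, rt) saturates the alkene, and the route is rejoined at 3.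

## Further compounds

F1 | step 1 | (E)-1,3-dimethoxy-5-(2-phenylethenyl)benzene | COc1cc(/C=C/c2ccccc2)cc(OC)c1
F2 | step 2 | 1,3-dimethoxy-2-(3-methylbut-2-en-1-yl)-5-(2-phenylethyl)benzene | COc1cc(CCc2ccccc2)cc(OC)c1CC=C(C)C
F3 | step 3 | 4-[3-bromo-2,6-dimethoxy-4-(2-phenylethyl)phenyl]-2-methylbutan-2-ol | COc1cc(CCc2ccccc2)c(Br)c(OC)c1CCC(C)(C)O
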